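Conventions used throughout: positions are given in cembrane numbering (ring carbons C1–C14; C15 and C16 are the lactone α-carbon and carbonyl, attached to C1 and O14; C17 is the exocyclic methylene; methyl groups sit on C4, C8 and C12). TBS = tert-butyldimethylsilyl.

Remark on the chemistry: the ring alkene of 13 is drawn (E), the isomer expected for a 14-membered ring, and the acetal carbon of 15–17 is carried as both epimers; neither feature reaches a stereocentre of the target.

## The problem

Crassocolide B (23) is a 14-membered carbocycle with a trans-fused α-methylene-γ-lactone across C1/C14. It carries (E)-trisubstituted alkenes at C7=C8 and C11=C12, a C3 acetate beside a free tertiary C4 carbinol, and an allylic C13 acetate next to the lactone oxygen. The five stereocentres form two groups, C3/C4 and C13/C14/C1, separated by eight ring atoms, so neither group can direct the other and each needs its own reagent control. Within the groups, C3/C4 is the result of adding two oxygens anti across an (E)-alkene, C13/C14 is an anti diol, and C1 is adjacent to C14 and can be set by it. The α-methylene lactone will not tolerate nucleophiles or basic fluoride, the 1,5-diene array and the allylic C13 oxygen are at risk in strong acid, and the tertiary hydroxyl must end free while two secondary ones are acetylated. The carbon chain C2–C13, with both alkenes and all three methyl groups, is that of farnesol (1). The enabling feature is that C2 is an unsubstituted methylene between C1 and C3, while O14 sits on the carbon next to C1. A C1=C2 ring alkene is therefore allylic to O14 and can accept a C15 radical tethered to O14; the lactone ring closes at C1, C2 returns to CH2, and the geometry of the alkene that closed the macrocycle is erased.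

## Retrosynthesis

**23 to 21 (C–O acetyl and O–Si bonds).** The two acetates are put on last, onto triol 22, because they would not survive the enolate chemistry that installs C17. Triol 22 comes from tris-silyl ether 21 by one acidic fluoride treatment. Silyl ethers on O3, O4 and O13 are preferred to a C3/C4 acetonide because they come off together without aqueous mineral acid, which the 1,5-diene and the allylic C13 oxygen would not welcome.

**21 to 18 (C15=C17).** The exocyclic methylene is cut back to the saturated lactone 18. An enolate Mannich reaction and elimination through 19 is the standard answer and asks only that the silyl ethers tolerate LiN(i-Pr)2.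

**18 to 15 (C1–C15; the lactone ring).** Lactone 18 is the oxidised form of lactol acetal 16, and 16 is opened at C1–C15 to bromoacetal 15. This cut is preferred to an ester enolate alkylation or a Claisen route because it uses the one unsubstituted ring position, C2, and needs no activating group at C1. It removes a ring and the C1 stereocentre in one stroke. The forward reaction must close 5-exo at C1 and place C15 trans to the C13 branch.

**15 to 13 and 14 (acetal C–O).** The tether is ethyl vinyl ether (14) and bromine, attached to the free C14 hydroxyl of macrocycle 13. The two lactone carbons thus arrive at the oxidation level of an aldehyde, which cyclises far better than an α-halo ester.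

**13 to 12 (C1=C2).** The macrocycle is opened at the alkene to diene 12 and closed by metathesis. No other ring bond offers a closure without stereochemical or geometric demands. The forward reaction has one serious competitor: a ruthenium carbene on C2 can close a six-membered ring onto C7=C8 and expel the rest of the chain. Two design choices counter this. The C14 hydroxyl is left free so that the catalyst loads at the C1 vinyl group, from which no small ring is possible. O3 and O4 carry separate bulky silyl ethers, not a cyclic acetal: a dioxolane would hold C2 and C5 cis, exactly the geometry of the six-membered closure, whereas vicinal silyl ethers keep them anti and shield the C2 vinyl group.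

**12 to 6 and 8 (C13–C14).** The anti C13/C14 diol with its vinyl group is cut between the carbinol carbons to primary allylic alcohol 6 and the allyl donor 8. An ether-bearing allylborane made by metalating an allyl ether has (Z) geometry and gives the syn diol, so it is not used. An iridium-catalysed transfer-hydrogenative alkoxyallylation passes through an (E)-alkoxyallyl metal and gives the anti isomer directly, from the alcohol oxidation level, with O14 already marked as a benzoate (10). Silylation of O13 (11) and reductive removal of the benzoate give 12.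

**6 to 4 (C13–O, O–Si).** The C13 oxygen is introduced by allylic oxidation of the (E)-methyl group of the terminal isopropylidene unit of bis-silyl ether 5. Compound 5 is the silylated form of ene-diol 4. This keeps every carbon of C2–C13 in one piece.

**4 to 1 (C2–CH2, C3–O, C4–O).** Ene-diol 4 is traced to the (2R,3R)-epoxy alcohol 2 of farnesol. A Payne rearrangement moves the epoxide to the chain end with inversion at C3, and a sulfonium ylide adds the carbon that becomes the C2 vinyl terminus. The net result is the anti diol of the (E)-alkene with the vinyl group in place, in two steps from 1. The longer sequence of acid opening, acetal formation, oxidation and methylenation would also have to defeat the preference of a 1,2,3-triol for the terminal acetonide.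

## Roads not taken

**Alternative 1:** The ring is cut at C6–C7. An open-chain precursor A1 carries the finished lactone, a C7 alkenyl iodide and a cyclopropanol at C4. Zerovalent palladium (from Pd(OAc)2 and a bulky biaryl phosphine) would insert into C7–I, open the cyclopropanol by β-carbon elimination and form C6–C7 by reductive elimination, giving the 14-membered C4 ketone A2.
- Merits: the ring closes at a bond with no stereocentre, the C7=C8 geometry is fixed in the iodide, and neither tin nor a ring alkene in competition with other alkenes is involved.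
- Weak points: cyclopropanol cross-coupling has little precedent as a macrocyclisation; the palladium homoenolate can undergo β-hydride elimination to an enone. The cyclopropanol must be made from an ester in a molecule that already holds a lactone. The C4 methyl group and C4 configuration still have to be added to A2 under control of C3 alone.
- Comparison: it is the better plan for convergence and for avoiding the radical step. The chosen plan fixes C4 in its first step by asymmetric epoxidation and takes C2–C13 from one starting material.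

**Alternative 2:** The ring is cut at C12–C13. Ynal A3, with a methyl-capped C11≡C12 alkyne and a C13 aldehyde, would be closed with Ni(cod)2, an N-heterocyclic carbene and Et3SiH to the silyl ether A4.
- Merits: one step forms the ring, the (E)-C11=C12 alkene and the protected C13 carbinol, and reductive ynal macrocyclisation is established for rings of this size. In step economy at the ring-closing stage it is better than the chosen plan, and it has no competing small-ring closure.
- Weak points: regiochemistry at an alkyl/methyl alkyne is ligand-dependent, and the C13 configuration rests on the C14 centre of an α-oxygenated, epimerisable aldehyde. The alkyne cannot come from farnesol, so the chain and the C1/C14 lactone centres must be built separately before ring closure.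
- Comparison: the chosen plan keeps both trisubstituted alkenes from farnesol, sets C13/C14 by one catalyst-controlled step and has no regiochemical question in the ring closure.

**Alternative 3:** The ring is cut at C3–C4. Keto-aldehyde A5 would be treated with SmI2 so that the C3 ketyl adds to the C4 methyl ketone, giving diol A6.
- Merits: the diol appears in the ring-forming step with no protecting groups at C3/C4, so the end game would be shorter than in the chosen plan.
- Weak points: two stereocentres are formed in a 14-membered closure with nothing nearby to direct them, so up to four diol isomers are possible. Aldehyde reduction or dimerisation can compete, and the lactone must survive the reductant.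
- Comparison: the chosen plan is longer at the end but sets C3/C4 with reagent control before the ring exists.

Key step: step 11

## Route

Step 1
Reactants: 1 (2E,6E)-farnesol
Product: 2 [(2R,3R)-3-[(3E)-4,8-dimethylnona-3,7-dien-1-yl]-3-methyloxiran-2-yl]methanol
Conditions: Ti(Oi-Pr)4 (cat.), D-(−)-diethyl tartrate (cat.), t-BuOOH, 4 Å MS, CH2Cl2, −20 °C
Reagents that add atoms: tert-butyl hydroperoxide, CC(C)(C)OO
Why: Sharpless asymmetric epoxidation of an (E)-allylic alcohol; the D-tartrate complex delivers oxygen to the face that gives the (2R,3R)-epoxide, and the two remote alkenes do not react because only the allylic alcohol binds titanium.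

Step 2
Reactants: 2 [(2R,3R)-3-[(3E)-4,8-dimethylnona-3,7-dien-1-yl]-3-methyloxiran-2-yl]methanol
Product: 4 (3S,4R,7E)-4,8,12-trimethyltrideca-1,7,11-triene-3,4-diol, via terminal epoxide 3 (not isolated)
Conditions: Me3S+ I− (5 equiv), n-BuLi (4.8 equiv), THF, −10 °C → rt
Reagents that add atoms: trimethylsulfonium iodide, C[S+](C)C.[I-]
Why: Payne rearrangement followed by sulfonium ylide homologation of an epoxide to an allylic alcohol: the primary alkoxide opens the epoxide at the secondary carbon with inversion, the ylide attacks the CH2 of terminal epoxide 3, and the resulting sulfonium salt loses Me2S to form the vinyl group. The tertiary centre is untouched and the secondary one is inverted once, which turns (2R,3R) into the (3S,4R) diol.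

Step 3
Reactants: 4 (3S,4R,7E)-4,8,12-trimethyltrideca-1,7,11-triene-3,4-diol
Product: 5 (3S,4R,7E)-3,4-bis(tert-butyldimethylsilyloxy)-4,8,12-trimethyltrideca-1,7,11-triene
Conditions: TBSOTf (3 equiv), 2,6-lutidine, CH2Cl2, 0 °C → rt
Reagents that add atoms: tert-butyldimethylsilyl trifluoromethanesulfonate, CC(C)(C)[Si](C)(C)OS(=O)(=O)C(F)(F)F
Why: Silylation with a silyl triflate, which is reactive enough for the tertiary hydroxyl; two acyclic silyl ethers are used so that C2 and C5 stay anti and the C2 vinyl group is shielded in step 9.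

Step 4
Reactants: 5 (3S,4R,7E)-3,4-bis(tert-butyldimethylsilyloxy)-4,8,12-trimethyltrideca-1,7,11-triene
Product: 6 (2E,6E,10R,11S)-10,11-bis(tert-butyldimethylsilyloxy)-2,6,10-trimethyltrideca-2,6,12-trien-1-ol
Conditions: SeO2 (cat.), t-BuOOH, salicylic acid (cat.), CH2Cl2, 0 °C → rt
Reagents that add atoms: tert-butyl hydroperoxide, CC(C)(C)OO (terminal oxidant; the oxygen is delivered through selenium dioxide, O=[Se]=O)
Why: Selenium dioxide allylic oxidation (ene reaction, then [2,3]-shift), which should favour the (E)-methyl of the terminal isopropylidene group over the internal alkene and the hindered vinyl group. Enal 9 formed by further oxidation is not lost, because it is the intermediate of step 6 and couples under the same catalyst once isopropanol is added.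

Step 5
Reactants: 7 acrolein
Product: 8 prop-2-ene-1,1-diyl dibenzoate
Conditions: benzoic anhydride, H2SO4 (cat.), CH2Cl2, 0 °C → rt
Reagents that add atoms: benzoic anhydride, O=C(OC(=O)c1ccccc1)c1ccccc1
Why: Acid-catalysed acylal formation from an aldehyde and an anhydride; it gives the gem-dibenzoate allyl donor in one operation.

Step 6
Reactants: 6 (2E,6E,10R,11S)-10,11-bis(tert-butyldimethylsilyloxy)-2,6,10-trimethyltrideca-2,6,12-trien-1-ol; 8 prop-2-ene-1,1-diyl dibenzoate
Product: 10 (3R,4S,5E,9E,13R,14S)-13,14-bis(tert-butyldimethylsilyloxy)-4-hydroxy-5,9,13-trimethylhexadeca-1,5,9,15-tetraen-3-yl benzoate, via enal 9 (not isolated)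
Conditions: [Ir(cod)Cl]2 (2.5 mol %), (R)-SEGPHOS (5 mol %), 4-chloro-3-nitrobenzoic acid (10 mol %), K3PO4 (1 equiv), THF, 90 °C
Reagents that add atoms: none
Why: Iridium-catalysed transfer-hydrogenative anti-alkoxyallylation (Krische-type carbonyl allylation from the alcohol oxidation level): the catalyst dehydrogenates 6 to enal 9, ionises 8 to an (E)-(benzoyloxy)allyl iridium species and adds it through a closed chair transition state. The anti C13/C14 relationship follows from the (E)-allyl geometry, and the absolute sense (Re face of the C13 aldehyde, giving 13S,14R) from the ligand. (R)-SEGPHOS is written by analogy with the sense known for simple aldehydes and is to be confirmed on a model enal, the (S)-ligand being equally available.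

Step 7
Reactants: 10 (3R,4S,5E,9E,13R,14S)-13,14-bis(tert-butyldimethylsilyloxy)-4-hydroxy-5,9,13-trimethylhexadeca-1,5,9,15-tetraen-3-yl benzoate
Product: 11 (3R,4S,5E,9E,13R,14S)-4,13,14-tris(tert-butyldimethylsilyloxy)-5,9,13-trimethylhexadeca-1,5,9,15-tetraen-3-yl benzoate
Conditions: TBSOTf, 2,6-lutidine, CH2Cl2, −78 → 0 °C
Reagents that add atoms: tert-butyldimethylsilyl trifluoromethanesulfonate, CC(C)(C)[Si](C)(C)OS(=O)(=O)C(F)(F)F
Why: Silyl ether formation at the hindered allylic C13 hydroxyl; the weak base and low temperature leave no opportunity for benzoate migration.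

Step 8
Reactants: 11 (3R,4S,5E,9E,13R,14S)-4,13,14-tris(tert-butyldimethylsilyloxy)-5,9,13-trimethylhexadeca-1,5,9,15-tetraen-3-yl benzoate
Product: 12 (3R,4S,5E,9E,13R,14S)-4,13,14-tris(tert-butyldimethylsilyloxy)-5,9,13-trimethylhexadeca-1,5,9,15-tetraen-3-ol
Conditions: i-Bu2AlH (2.5 equiv), CH2Cl2, −78 °C; Rochelle salt work-up
Reagents that add atoms: none
Why: Reductive cleavage of the benzoate with an aluminium hydride; no alkoxide base is present, so the neighbouring silyl group should not migrate from O13 to O14.

Step 9
Reactants: 12 (3R,4S,5E,9E,13R,14S)-4,13,14-tris(tert-butyldimethylsilyloxy)-5,9,13-trimethylhexadeca-1,5,9,15-tetraen-3-ol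
Product: 13 (1R,2E,4S,5R,8E,12E,14S)-4,5,14-tris(tert-butyldimethylsilyloxy)-5,9,13-trimethylcyclotetradeca-2,8,12-trien-1-ol
Conditions: second-generation Grubbs catalyst RuCl2(=CHPh)(H2IMes)(PCy3) (10 mol %), CH2Cl2 (1 mM), 40 °C
Reagents that add atoms: none
Why: Ring-closing olefin metathesis of two monosubstituted alkenes. The catalyst should load at the C1 vinyl group beside the free C14 hydroxyl, from which only the 14-membered closure is productive, while the C2 vinyl group is shielded by the two silyl ethers. Either alkene geometry would serve because C2 ends as CH2.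

Step 10
Reactants: 13 (1R,2E,4S,5R,8E,12E,14S)-4,5,14-tris(tert-butyldimethylsilyloxy)-5,9,13-trimethylcyclotetradeca-2,8,12-trien-1-ol; 14 ethyl vinyl ether
Product: 15 (1R,2E,4S,5R,8E,12E,14S)-1-(2-bromo-1-ethoxyethoxy)-4,5,14-tris(tert-butyldimethylsilyloxy)-5,9,13-trimethylcyclotetradeca-2,8,12-triene (both acetal epimers)
Conditions: ethyl vinyl ether (10 equiv), N-bromosuccinimide (1.5 equiv), CH2Cl2, −40 → 0 °C
Reagents that add atoms: N-bromosuccinimide, BrN1C(=O)CCC1=O
Why: Bromoacetalisation (bromination of the enol ether and capture of the oxocarbenium ion by the C14 hydroxyl); the excess of the far more electron-rich vinyl ether at low temperature keeps the bromine source away from the ring alkenes.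

Step 11
Reactants: 15 (1R,2E,4S,5R,8E,12E,14S)-1-(2-bromo-1-ethoxyethoxy)-4,5,14-tris(tert-butyldimethylsilyloxy)-5,9,13-trimethylcyclotetradeca-2,8,12-triene
Product: 16 (1R,3S,4R,7E,11E,13S,14R)-3,4,13-tris(tert-butyldimethylsilyloxy)-16-ethoxy-4,8,12-trimethyl-15-oxabicyclo[12.3.0]heptadeca-7,11-diene (both C16 epimers)
Conditions: Bu3SnH (1.3 equiv, held near 0.02 M by syringe pump), AIBN (0.1 equiv), benzene, 80 °C
Reagents that add atoms: none
Why: Tin hydride Ueno–Stork cyclisation of the bromoacetal of an allylic alcohol, applied here to a ring alkene. The tributyltin radical abstracts bromine; the primary C15 radical, held on O14 by the acetal, adds to C1 in a 5-exo-trig closure that forms C1–C15 and the tetrahydrofuran ring, and the secondary C2 radical takes hydrogen from Bu3SnH and carries the chain. Attack at C1 (5-exo) is favoured over attack at C2 (6-endo) on stereoelectronic grounds, and both trisubstituted alkenes are out of reach of the tether. The new centre C1 is set by C14: in the chair-like transition state the C13 branch on C14 lies pseudo-equatorial and C15 adds to the alkene face anti to it, which places C13 and C2 trans on the new ring (trans fusion, 1R); the ten-atom bridge of the (E)-macrocycle spans these two positions without strain. The step needs the closure to outrun reduction of the first radical, and the C2 radical to be reduced before it can add across the ring to C7=C8; holding the hydride near 0.02 M, not at high dilution, is meant to satisfy both. The acetal carbon stays a mixture of epimers and is removed in step 13.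

Step 12
Reactants: 16 (1R,3S,4R,7E,11E,13S,14R)-3,4,13-tris(tert-butyldimethylsilyloxy)-16-ethoxy-4,8,12-trimethyl-15-oxabicyclo[12.3.0]heptadeca-7,11-diene
Product: 17 (1R,3S,4R,7E,11E,13S,14R)-3,4,13-tris(tert-butyldimethylsilyloxy)-4,8,12-trimethyl-15-oxabicyclo[12.3.0]heptadeca-7,11-dien-16-ol (both C16 epimers)
Conditions: AcOH/THF/H2O (3:1:1), 40 °C
Reagents that add atoms: water, O
Why: Acid hydrolysis of a 2-alkoxytetrahydrofuran under the mild conditions used for tetrahydropyranyl ethers, which secondary and tertiary TBS ethers should survive.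

Step 13
Reactants: 17 (1R,3S,4R,7E,11E,13S,14R)-3,4,13-tris(tert-butyldimethylsilyloxy)-4,8,12-trimethyl-15-oxabicyclo[12.3.0]heptadeca-7,11-dien-16-ol
Product: 18 (1R,3S,4R,7E,11E,13S,14R)-3,4,13-tris(tert-butyldimethylsilyloxy)-4,8,12-trimethyl-15-oxabicyclo[12.3.0]heptadeca-7,11-dien-16-one
Conditions: (n-Pr4N)RuO4 (5 mol %), N-methylmorpholine N-oxide (1.5 equiv), 4 Å MS, CH2Cl2, rt
Reagents that add atoms: none
Why: Ley–Griffith oxidation of a lactol to the lactone under neutral conditions that leave alkenes and silyl ethers alone.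

Step 14
Reactants: 18 (1R,3S,4R,7E,11E,13S,14R)-3,4,13-tris(tert-butyldimethylsilyloxy)-4,8,12-trimethyl-15-oxabicyclo[12.3.0]heptadeca-7,11-dien-16-one
Product: 19 (1R,3S,4R,7E,11E,13S,14R)-3,4,13-tris(tert-butyldimethylsilyloxy)-17-[(dimethylamino)methyl]-4,8,12-trimethyl-15-oxabicyclo[12.3.0]heptadeca-7,11-dien-16-one (configuration at C17 of this name, the lactone α-carbon, immaterial)
Conditions: LiN(i-Pr)2 (1.3 equiv), THF, −78 °C; then Eschenmoser's salt (Me2N=CH2 I, 3 equiv), −78 °C → rt
Reagents that add atoms: N,N-dimethylmethyleneiminium iodide, C[N+](C)=C.[I-]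
Why: Mannich reaction of the lactone lithium enolate with a preformed iminium salt; the α-carbon has no β-leaving group, and its configuration is erased in step 15.

Step 15
Reactants: 19 (1R,3S,4R,7E,11E,13S,14R)-3,4,13-tris(tert-butyldimethylsilyloxy)-17-[(dimethylamino)methyl]-4,8,12-trimethyl-15-oxabicyclo[12.3.0]heptadeca-7,11-dien-16-one
Product: 21 (1R,3S,4R,7E,11E,13S,14R)-3,4,13-tris(tert-butyldimethylsilyloxy)-4,8,12-trimethyl-17-methylidene-15-oxabicyclo[12.3.0]heptadeca-7,11-dien-16-one, via ammonium iodide 20 (not isolated)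
Conditions: MeI (excess), MeOH, rt; concentrate; then sat. aq. NaHCO3, CH2Cl2, rt
Reagents that add atoms: none
Why: Quaternisation of the Mannich base and E1cB elimination of trimethylamine, the standard second half of lactone α-methylenation; the bicarbonate is too weak a base to add to the product.

Step 16
Reactants: 21 (1R,3S,4R,7E,11E,13S,14R)-3,4,13-tris(tert-butyldimethylsilyloxy)-4,8,12-trimethyl-17-methylidene-15-oxabicyclo[12.3.0]heptadeca-7,11-dien-16-one
Product: 22 (1R,3S,4R,7E,11E,13S,14R)-3,4,13-trihydroxy-4,8,12-trimethyl-17-methylidene-15-oxabicyclo[12.3.0]heptadeca-7,11-dien-16-one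
Conditions: 48% aq. HF, MeCN, 0 °C → rt
Reagents that add atoms: none
Why: Fluoride-mediated desilylation under mildly acidic conditions, strong enough for the tertiary silyl ether; basic fluoride is avoided because free alkoxides could add to the methylene lactone or trigger translactonisation.

Step 17
Reactants: 22 (1R,3S,4R,7E,11E,13S,14R)-3,4,13-trihydroxy-4,8,12-trimethyl-17-methylidene-15-oxabicyclo[12.3.0]heptadeca-7,11-dien-16-one
Product: 23 crassocolide B, (1R,3S,4R,7E,11E,13S,14R)-4-hydroxy-4,8,12-trimethyl-17-methylidene-16-oxo-15-oxabicyclo[12.3.0]heptadeca-7,11-diene-3,13-diyl diacetate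
Conditions: Ac2O (3 equiv), pyridine, DMAP (cat.), CH2Cl2, 0 °C → rt
Reagents that add atoms: acetic anhydride, CC(=O)OC(C)=O
Why: DMAP-catalysed acetylation; the two secondary hydroxyls should react at room temperature while the tertiary C4 hydroxyl is left free under these unforced conditions.

## Compound list

1 | (2E,6E)-farnesol | CC(C)=CCC/C(C)=C/CC/C(C)=C/CO | starting material
2 | [(2R,3R)-3-[(3E)-4,8-dimethylnona-3,7-dien-1-yl]-3-methyloxiran-2-yl]methanol | OC[C@H]1O[C@]1(C)CC/C=C(\C)CCC=C(C)C | intermediate
3 | (2R,5E)-6,10-dimethyl-2-[(2S)-oxiran-2-yl]undeca-5,9-dien-2-ol (terminal epoxide, not isolated) | C1O[C@@H]1[C@](C)(O)CC/C=C(\C)CCC=C(C)C | intermediate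
4 | (3S,4R,7E)-4,8,12-trimethyltrideca-1,7,11-triene-3,4-diol | C=C[C@H](O)[C@](C)(O)CC/C=C(\C)CCC=C(C)C | intermediate
5 | (3S,4R,7E)-3,4-bis(tert-butyldimethylsilyloxy)-4,8,12-trimethyltrideca-1,7,11-triene | C=C[C@H](O[Si](C)(C)C(C)(C)C)[C@](C)(O[Si](C)(C)C(C)(C)C)CC/C=C(\C)CCC=C(C)C | intermediate
6 | (2E,6E,10R,11S)-10,11-bis(tert-butyldimethylsilyloxy)-2,6,10-trimethyltrideca-2,6,12-trien-1-ol | C=C[C@H](O[Si](C)(C)C(C)(C)C)[C@](C)(O[Si](C)(C)C(C)(C)C)CC/C=C(\C)CC/C=C(\C)CO | intermediate
7 | acrolein | C=CC=O | starting material
8 | prop-2-ene-1,1-diyl dibenzoate | C=CC(OC(=O)c1ccccc1)OC(=O)c1ccccc1 | intermediate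
9 | (2E,6E,10R,11S)-10,11-bis(tert-butyldimethylsilyloxy)-2,6,10-trimethyltrideca-2,6,12-trienal (not isolated) | C=C[C@H](O[Si](C)(C)C(C)(C)C)[C@](C)(O[Si](C)(C)C(C)(C)C)CC/C=C(\C)CC/C=C(\C)C=O | intermediate
10 | (3R,4S,5E,9E,13R,14S)-13,14-bis(tert-butyldimethylsilyloxy)-4-hydroxy-5,9,13-trimethylhexadeca-1,5,9,15-tetraen-3-yl benzoate | C=C[C@H](O[Si](C)(C)C(C)(C)C)[C@](C)(O[Si](C)(C)C(C)(C)C)CC/C=C(\C)CC/C=C(\C)[C@H](O)[C@H](OC(=O)c1ccccc1)C=C | intermediate
11 | (3R,4S,5E,9E,13R,14S)-4,13,14-tris(tert-butyldimethylsilyloxy)-5,9,13-trimethylhexadeca-1,5,9,15-tetraen-3-yl benzoate | C=C[C@H](O[Si](C)(C)C(C)(C)C)[C@](C)(O[Si](C)(C)C(C)(C)C)CC/C=C(\C)CC/C=C(\C)[C@H](O[Si](C)(C)C(C)(C)C)[C@H](OC(=O)c1ccccc1)C=C | intermediate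
12 | (3R,4S,5E,9E,13R,14S)-4,13,14-tris(tert-butyldimethylsilyloxy)-5,9,13-trimethylhexadeca-1,5,9,15-tetraen-3-ol | C=C[C@H](O[Si](C)(C)C(C)(C)C)[C@](C)(O[Si](C)(C)C(C)(C)C)CC/C=C(\C)CC/C=C(\C)[C@H](O[Si](C)(C)C(C)(C)C)[C@H](O)C=C | intermediate
13 | (1R,2E,4S,5R,8E,12E,14S)-4,5,14-tris(tert-butyldimethylsilyloxy)-5,9,13-trimethylcyclotetradeca-2,8,12-trien-1-ol | O[C@@H]1/C=C/[C@H](O[Si](C)(C)C(C)(C)C)[C@](C)(O[Si](C)(C)C(C)(C)C)CC/C=C(\C)CC/C=C(\C)[C@@H]1O[Si](C)(C)C(C)(C)C | intermediate
14 | ethyl vinyl ether | C=COCC | starting material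
15 | (1R,2E,4S,5R,8E,12E,14S)-1-(2-bromo-1-ethoxyethoxy)-4,5,14-tris(tert-butyldimethylsilyloxy)-5,9,13-trimethylcyclotetradeca-2,8,12-triene, both acetal epimers | BrCC(OCC)O[C@@H]1/C=C/[C@H](O[Si](C)(C)C(C)(C)C)[C@](C)(O[Si](C)(C)C(C)(C)C)CC/C=C(\C)CC/C=C(\C)[C@@H]1O[Si](C)(C)C(C)(C)C | intermediate
16 | (1R,3S,4R,7E,11E,13S,14R)-3,4,13-tris(tert-butyldimethylsilyloxy)-16-ethoxy-4,8,12-trimethyl-15-oxabicyclo[12.3.0]heptadeca-7,11-diene, both C16 epimers | C1C(OCC)O[C@@H]2[C@@H]1C[C@H](O[Si](C)(C)C(C)(C)C)[C@](C)(O[Si](C)(C)C(C)(C)C)CC/C=C(\C)CC/C=C(\C)[C@@H]2O[Si](C)(C)C(C)(C)C | intermediate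
17 | (1R,3S,4R,7E,11E,13S,14R)-3,4,13-tris(tert-butyldimethylsilyloxy)-4,8,12-trimethyl-15-oxabicyclo[12.3.0]heptadeca-7,11-dien-16-ol, both C16 epimers | C1C(O)O[C@@H]2[C@@H]1C[C@H](O[Si](C)(C)C(C)(C)C)[C@](C)(O[Si](C)(C)C(C)(C)C)CC/C=C(\C)CC/C=C(\C)[C@@H]2O[Si](C)(C)C(C)(C)C | intermediate
18 | (1R,3S,4R,7E,11E,13S,14R)-3,4,13-tris(tert-butyldimethylsilyloxy)-4,8,12-trimethyl-15-oxabicyclo[12.3.0]heptadeca-7,11-dien-16-one | C1C(=O)O[C@@H]2[C@@H]1C[C@H](O[Si](C)(C)C(C)(C)C)[C@](C)(O[Si](C)(C)C(C)(C)C)CC/C=C(\C)CC/C=C(\C)[C@@H]2O[Si](C)(C)C(C)(C)C | intermediate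
19 | 17-[(dimethylamino)methyl] derivative of 18 (α-carbon configuration immaterial) | CN(C)CC1C(=O)O[C@@H]2[C@@H]1C[C@H](O[Si](C)(C)C(C)(C)C)[C@](C)(O[Si](C)(C)C(C)(C)C)CC/C=C(\C)CC/C=C(\C)[C@@H]2O[Si](C)(C)C(C)(C)C | intermediate
20 | trimethylammonium iodide of 19 (not isolated) | C[N+](C)(C)CC1C(=O)O[C@@H]2[C@@H]1C[C@H](O[Si](C)(C)C(C)(C)C)[C@](C)(O[Si](C)(C)C(C)(C)C)CC/C=C(\C)CC/C=C(\C)[C@@H]2O[Si](C)(C)C(C)(C)C.[I-] | intermediate
21 | (1R,3S,4R,7E,11E,13S,14R)-3,4,13-tris(tert-butyldimethylsilyloxy)-4,8,12-trimethyl-17-methylidene-15-oxabicyclo[12.3.0]heptadeca-7,11-dien-16-one | C=C1C(=O)O[C@@H]2[C@@H]1C[C@H](O[Si](C)(C)C(C)(C)C)[C@](C)(O[Si](C)(C)C(C)(C)C)CC/C=C(\C)CC/C=C(\C)[C@@H]2O[Si](C)(C)C(C)(C)C | intermediate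
22 | (1R,3S,4R,7E,11E,13S,14R)-3,4,13-trihydroxy-4,8,12-trimethyl-17-methylidene-15-oxabicyclo[12.3.0]heptadeca-7,11-dien-16-one | C=C1C(=O)O[C@@H]2[C@@H]1C[C@H](O)[C@](C)(O)CC/C=C(\C)CC/C=C(\C)[C@@H]2O | intermediate
23 | crassocolide B | C=C1C(=O)O[C@@H]2[C@@H]1C[C@H](OC(C)=O)[C@](C)(O)CC/C=C(\C)CC/C=C(\C)[C@@H]2OC(C)=O | target

## Step count and risks

Total: 17 steps. Longest linear sequence: 16 steps from farnesol (steps 1–4 and 6–17); step 5 makes the allyl donor.

**Step 11 (key step).** The processes most likely to interfere are: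
- addition of the secondary C2 radical across the ring to C7=C8;
- hydrogen abstraction by the first radical from C13–H, which is allylic, α to oxygen and reachable through a six-membered transition state;
- incomplete facial control at C1 if the macrocycle prefers a conformation that exposes the other alkene face.

Fallback, from 13: acylation with trichloroacetyl chloride and pyridine gives the trichloroacetate F1. Atom-transfer radical cyclisation with monovalent copper (CuCl, 2,2′-bipyridine, 1,2-dichloroethane, sealed tube, 110–140 °C) closes the same C1–C15 bond 5-exo and caps C2 at once with chlorine, giving the trichloro lactone F2 with no hydride present and no free C2 radical to wander. Exhaustive dechlorination with concentrated Bu3SnH and AIBN, where hydrogen transfer is far faster than any transannular step, rejoins the route at 18, which also saves steps 12 and 13.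

**Step 9.** The process to fear is catalyst loading at the C2 vinyl group followed by six-membered ring closure onto C7=C8 with loss of the C8–C14 segment; oligomerisation at insufficient dilution is the second concern. Fallback, from 12: one equivalent of mCPBA (CH2Cl2, NaHCO3, −20 °C) should epoxidise the most electron-rich alkene, C7=C8, giving the 7,8-epoxide F3 (C11=C12 is deactivated by the allylic silyloxy group, and the vinyl groups are monosubstituted). With that alkene masked no small-ring closure exists, and metathesis under the conditions of step 9 should give the macrocyclic epoxide F4. Stereospecific deoxygenation with Ph3P=Se and CF3CO2H in CH2Cl2 restores the (E)-alkene and rejoins the route at 13.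

**Step 2.** The Payne equilibrium of a trisubstituted epoxy alcohol lies far on the side of 2, and as a lithium alkoxide in THF it may be established too slowly, so the ylide could decompose before terminal epoxide 3 is intercepted. Fallback, from 2: aqueous NaOH in t-BuOH at 70 °C performs the Payne rearrangement and opens the terminal epoxide with hydroxide to the (2S,3R)-triol F5. Selective sulfonylation of the primary hydroxyl (TsCl, Et3N, Bu2SnO cat.) gives the monotosylate F6, and K2CO3 in MeOH closes it to 3, now isolated. Treating 3 with the ylide under the conditions of step 2 gives 4.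

**Step 6.** Possible failures are eroded face selectivity with the α-branched enal, isomerisation of the allylic alcohol by iridium hydride, and 1,2-benzoyl migration from O14 to O13 under phosphate at 90 °C, which would blur which oxygen is free. Fallback, from 6:
- MnO2 gives enal 9, now isolated.
- Brown alkoxyallylboration with the (Z)-γ-alkoxyallylborane made from allyl 4-methoxybenzyl ether (s-BuLi, then (−)-Ipc2BOMe, BF3·OEt2, −78 °C) should add to the Si face and give the syn (13R,14R) adduct F7.
- Dess–Martin oxidation gives the enone F8, which is used at once.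
- Chelation-controlled reduction with Zn(BH4)2 should give the anti (13S,14R) alcohol F9.
- Silylation (TBSOTf, 2,6-lutidine) gives the silyl ether F10, and DDQ removes the 4-methoxybenzyl group to rejoin the route at 12.

## Further compounds

F1 | step 11 | trichloroacetate of 13 at O14 | ClC(Cl)(Cl)C(=O)O[C@@H]1/C=C/[C@H](O[Si](C)(C)C(C)(C)C)[C@](C)(O[Si](C)(C)C(C)(C)C)CC/C=C(\C)CC/C=C(\C)[C@@H]1O[Si](C)(C)C(C)(C)C
F2 | step 11 | 2,15,15-trichloro derivative of lactone 18 (cembrane numbering; C2 configuration immaterial) | ClC1(Cl)C(=O)O[C@@H]2[C@@H]1C(Cl)[C@H](O[Si](C)(C)C(C)(C)C)[C@](C)(O[Si](C)(C)C(C)(C)C)CC/C=C(\C)CC/C=C(\C)[C@@H]2O[Si](C)(C)C(C)(C)C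
F3 | step 9 | 7,8-epoxide of 12 (cembrane numbering; trans epoxide from the (E)-alkene, one of two face isomers drawn) | C=C[C@H](O[Si](C)(C)C(C)(C)C)[C@](C)(O[Si](C)(C)C(C)(C)C)CC[C@H]1O[C@]1(C)CC/C=C(\C)[C@H](O[Si](C)(C)C(C)(C)C)[C@H](O)C=C
F4 | step 9 | 7,8-epoxide of macrocycle 13 (cembrane numbering; one of two face isomers drawn) | O[C@@H]1/C=C/[C@H](O[Si](C)(C)C(C)(C)C)[C@](C)(O[Si](C)(C)C(C)(C)C)CC[C@H]2O[C@]2(C)CC/C=C(\C)[C@@H]1O[Si](C)(C)C(C)(C)C
F5 | step 2 | (2S,3R,6E)-3,7,11-trimethyldodeca-6,10-diene-1,2,3-triol | OC[C@H](O)[C@](C)(O)CC/C=C(\C)CCC=C(C)C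
F6 | step 2 | (2S,3R,6E)-2,3-dihydroxy-3,7,11-trimethyldodeca-6,10-dien-1-yl 4-methylbenzenesulfonate | Cc1ccc(cc1)S(=O)(=O)OC[C@H](O)[C@](C)(O)CC/C=C(\C)CCC=C(C)C
F7 | step 6 | (3R,4R,5E,9E,13R,14S)-13,14-bis(tert-butyldimethylsilyloxy)-3-(4-methoxybenzyloxy)-5,9,13-trimethylhexadeca-1,5,9,15-tetraen-4-ol | C=C[C@H](O[Si](C)(C)C(C)(C)C)[C@](C)(O[Si](C)(C)C(C)(C)C)CC/C=C(\C)CC/C=C(\C)[C@@H](O)[C@H](OCc1ccc(OC)cc1)C=C
F8 | step 6 | (3R,5E,9E,13R,14S)-13,14-bis(tert-butyldimethylsilyloxy)-3-(4-methoxybenzyloxy)-5,9,13-trimethylhexadeca-1,5,9,15-tetraen-4-one | C=C[C@H](O[Si](C)(C)C(C)(C)C)[C@](C)(O[Si](C)(C)C(C)(C)C)CC/C=C(\C)CC/C=C(\C)C(=O)[C@H](OCc1ccc(OC)cc1)C=C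
F9 | step 6 | (3R,4S,5E,9E,13R,14S)-13,14-bis(tert-butyldimethylsilyloxy)-3-(4-methoxybenzyloxy)-5,9,13-trimethylhexadeca-1,5,9,15-tetraen-4-ol | C=C[C@H](O[Si](C)(C)C(C)(C)C)[C@](C)(O[Si](C)(C)C(C)(C)C)CC/C=C(\C)CC/C=C(\C)[C@H](O)[C@H](OCc1ccc(OC)cc1)C=C
F10 | step 6 | (3R,4S,5E,9E,13R,14S)-4,13,14-tris(tert-butyldimethylsilyloxy)-3-(4-methoxybenzyloxy)-5,9,13-trimethylhexadeca-1,5,9,15-tetraene | C=C[C@H](O[Si](C)(C)C(C)(C)C)[C@](C)(O[Si](C)(C)C(C)(C)C)CC/C=C(\C)CC/C=C(\C)[C@H](O[Si](C)(C)C(C)(C)C)[C@H](OCc1ccc(OC)cc1)C=C
A1 | alternative 1 | open-chain lactone with (E)-C7 alkenyl iodide, C3 4-methoxybenzyl ether, C13 OTBS and C4 cyclopropanol | C1C(=O)O[C@H]([C@@H]1C[C@H](OCc2ccc(OC)cc2)C2(O)CC2)[C@@H](O[Si](C)(C)C(C)(C)C)/C(C)=C/CC/C(C)=C/I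
A2 | alternative 1 | 14-membered C4 ketone with saturated lactone, C3 4-methoxybenzyl ether and C13 OTBS | C1C(=O)O[C@@H]2[C@@H]1C[C@H](OCc3ccc(OC)cc3)C(=O)CC/C=C(\C)CC/C=C(\C)[C@@H]2O[Si](C)(C)C(C)(C)C
A3 | alternative 2 | open-chain ynal: C13 aldehyde on the lactone, C3/C4 acetonide, methyl-capped C11≡C12 alkyne | C1C(=O)O[C@H]([C@@H]1C[C@@H]2OC(C)(C)O[C@]2(C)CC/C=C(\C)CCC#CC)C=O
A4 | alternative 2 | 14-membered carbocycle with C13 triethylsilyl ether, saturated lactone and C3/C4 acetonide | C1C(=O)O[C@@H]2[C@@H]1C[C@@H]3OC(C)(C)O[C@]3(C)CC/C=C(\C)CC/C=C(\C)[C@@H]2O[Si](CC)(CC)CC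
A5 | alternative 3 | open-chain keto-aldehyde: C3 aldehyde, C4 methyl ketone, saturated lactone, C13 OTBS | C1C(=O)O[C@H]([C@@H]1CC=O)[C@@H](O[Si](C)(C)C(C)(C)C)/C(C)=C/CC/C(C)=C/CCC(C)=O
A6 | alternative 3 | 14-membered C3,C4-diol with saturated lactone and C13 OTBS | C1C(=O)O[C@@H]2[C@@H]1C[C@H](O)[C@](C)(O)CC/C=C(\C)CC/C=C(\C)[C@@H]2O[Si](C)(C)C(C)(C)C
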